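Nymphaeol A 23 ⇐ tetra-MOM ether 22 (acid solvolysis, last step). Rings A and B are bought; ring C is the only ring that is made.
Ring C (O1–C2–C3–C4–C4a–C8a) ⇐ four-membered β-lactone 18 (O1–C2–C3–C4, closed by the O1–C4 acyl bond) + aryne 19 (C4a≡C8a of ring A). The two aryne carbons are inserted into the O1–C4 bond, a strain-driven 4 → 6 ring expansion that forms O1–C8a and C4–C4a in one operation.
Enabling feature: O1–C2–C3–C4(=O) of ring C is a β-hydroxy acid unit, so it can be stored as a strained lactone that already carries (S)-C2. The other two ring atoms are neighbouring carbons of ring A, and the C5 oxygen beside C4a polarises the aryne (O to C8a, acyl to C4a). The geranyl carbon C6 is para to C8a, on the mirror plane of phenol 7, so a 6- versus 8-geranyl problem never arises.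
Aryne precursor 11 ⇐ phloroglucinol 1 + geranyl bromide 4 (directed ortho-metalation, iodination, retro-Brook shift, triflation). Lactone 18 ⇐ 3',4'-dihydroxyacetophenone 12 (Claisen condensation, asymmetric transfer hydrogenation, lactonisation).
Order of ring formation: four-membered lactone (step 11), then its expansion to ring C (step 12).

Key step: step 12

Remark: flavanone numbering is used (O1, C2, C3, C4, C4a, C5 to C8, C8a; ring A = benzo ring, ring B = catechol ring, ring C = pyranone ring). The stereocentre of the target reads (2S). "Geranyl" means (2E)-3,7-dimethylocta-2,6-dien-1-yl and MOM means CH2OCH3.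

Step 1
Reactants: 1 phloroglucinol (benzene-1,3,5-triol)
Product: 2 3,5-bis(methoxymethoxy)phenol
Conditions: MOMCl (2.0 equiv), iPr2NEt, DMF, 0 °C to rt; chromatography
Reagents that add atoms: chloromethyl methyl ether, COCCl
Why: Williamson-type O-alkylation of three equivalent phenol groups, so two equivalents of MOMCl should make the bis-ether the main member of a statistical mixture from which it is separated by chromatography.

Step 2
Reactants: 2 3,5-bis(methoxymethoxy)phenol
Product: 3 [3,5-bis(methoxymethoxy)phenoxy]triisopropylsilane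
Conditions: TIPSCl, imidazole, DMF, rt
Reagents that add atoms: chlorotriisopropylsilane, CC(C)[Si](Cl)(C(C)C)C(C)C
Why: Silyl ether formation at the only free OH; the bulky TIPS group survives n-BuLi and shields its two neighbouring C–H bonds, which leaves the position between the two OMOM groups as the only site for the next lithiation.

Step 3
Reactants: 3 [3,5-bis(methoxymethoxy)phenoxy]triisopropylsilane; 4 geranyl bromide
Product: 6 [4-geranyl-3,5-bis(methoxymethoxy)phenoxy]triisopropylsilane, via aryllithium 5 (not isolated)
Conditions: n-BuLi, THF, 0 °C, 1 h; CuI (10 mol %), 4, −78 °C to rt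
Reagents that add atoms: none
Why: Directed ortho-metalation at the C–H flanked by two chelating OMOM groups followed by copper-catalysed SN2 allylation of the aryl metal with the primary allylic bromide, which should keep the linear E-geranyl chain and creates no stereocentre.

Step 4
Reactants: 6 [4-geranyl-3,5-bis(methoxymethoxy)phenoxy]triisopropylsilane
Product: 7 4-geranyl-3,5-bis(methoxymethoxy)phenol
Conditions: TBAF, THF, 0 °C
Reagents that add atoms: none
Why: Fluoride-induced cleavage of the aryl silyl ether, under which MOM acetals and the two trisubstituted alkenes are inert.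

Step 5
Reactants: 7 4-geranyl-3,5-bis(methoxymethoxy)phenol
Product: 8 4-geranyl-2-iodo-3,5-bis(methoxymethoxy)phenol
Conditions: I2 (1.0 equiv), NaHCO3, THF–H2O, 0 °C
Reagents that add atoms: iodine, II
Why: Electrophilic aromatic iodination of a phenoxide activated by three oxygen donors, far faster than any reaction of iodine at the trisubstituted alkenes; the two open ring positions are related by the mirror plane through C1 and C4 of the phenol, so only one mono-iodide can form.

Step 6
Reactants: 8 4-geranyl-2-iodo-3,5-bis(methoxymethoxy)phenol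
Product: 11 4-geranyl-3,5-bis(methoxymethoxy)-2-(trimethylsilyl)phenyl trifluoromethanesulfonate, via TMS ether 9 (not isolated), via lithium silylphenoxide 10 (not isolated)
Conditions: (Me3Si)2NH, THF, 65 °C, then evaporation; n-BuLi, THF, −78 °C; Tf2O, −78 to 0 °C
Reagents that add atoms: hexamethyldisilazane, C[Si](C)(C)N[Si](C)(C)C; trifluoromethanesulfonic anhydride, O=S(=O)(OS(=O)(=O)C(F)(F)F)C(F)(F)F
Why: O-silylation, iodine–lithium exchange and retro-Brook rearrangement (1,3-shift of silicon from O to the ortho carbanion) followed by O-triflation, the standard entry to 2-silylaryl triflates; the exchange at −78 °C outruns deprotonation of the benzylic allylic CH2.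

Step 7
Reactants: 12 3',4'-dihydroxyacetophenone
Product: 13 3',4'-bis(methoxymethoxy)acetophenone
Conditions: MOMCl, iPr2NEt, CH2Cl2, 0 °C to rt
Reagents that add atoms: chloromethyl methyl ether, COCCl
Why: Williamson-type O-alkylation of both catechol OH groups, giving base- and fluoride-stable acetals that fall off together with those of ring A at the end.

Step 8
Reactants: 13 3',4'-bis(methoxymethoxy)acetophenone
Product: 14 ethyl 3-[3,4-bis(methoxymethoxy)phenyl]-3-oxopropanoate
Conditions: NaH, (EtO)2CO, THF, reflux; AcOH quench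
Reagents that add atoms: diethyl carbonate, CCOC(=O)OCC
Why: Crossed Claisen condensation of the methyl ketone enolate with non-enolisable diethyl carbonate, driven to completion by deprotonation of the β-keto ester.

Step 9
Reactants: 14 ethyl 3-[3,4-bis(methoxymethoxy)phenyl]-3-oxopropanoate
Product: 15 ethyl (3S)-3-[3,4-bis(methoxymethoxy)phenyl]-3-hydroxypropanoate
Conditions: RuCl(p-cymene)[(S,S)-TsDPEN] (1 mol %), HCO2H–Et3N (5:2), 30 °C
Reagents that add atoms: none
Why: Noyori asymmetric transfer hydrogenation of an aryl ketone; the (S,S)-TsDPEN ligand places the aryl group beside the η6-arene as it does for acetophenone and so should deliver the (S)-carbinol, which becomes C2 of the target.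

Step 10
Reactants: 15 ethyl (3S)-3-[3,4-bis(methoxymethoxy)phenyl]-3-hydroxypropanoate
Product: 16 (3S)-3-[3,4-bis(methoxymethoxy)phenyl]-3-hydroxypropanoic acid
Conditions: LiOH, THF–H2O, 0 °C to rt; cold 1 M HCl to pH 4
Reagents that add atoms: lithium hydroxide, [Li+].[OH-]
Why: Ester saponification at low temperature, which avoids retro-aldol cleavage and dehydration and leaves the stereocentre and the MOM acetals untouched, the acidification being stopped at pH 4.

Step 11
Reactants: 16 (3S)-3-[3,4-bis(methoxymethoxy)phenyl]-3-hydroxypropanoic acid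
Product: 18 (4S)-4-[3,4-bis(methoxymethoxy)phenyl]oxetan-2-one, via mixed sulfonic anhydride 17 (not isolated)
Conditions: PhSO2Cl, pyridine, 0 to 4 °C
Reagents that add atoms: none
Why: Carboxyl-group activation as the mixed sulfonic anhydride and 4-exo-trig attack of the free hydroxyl group (β-lactonisation of a β-hydroxy acid), in which the C–O bond at the stereocentre is not broken, so that (S) is retained.

Step 12
Reactants: 11 4-geranyl-3,5-bis(methoxymethoxy)-2-(trimethylsilyl)phenyl trifluoromethanesulfonate; 18 (4S)-4-[3,4-bis(methoxymethoxy)phenyl]oxetan-2-one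
Product: 22 (2S)-2-[3,4-bis(methoxymethoxy)phenyl]-6-geranyl-5,7-bis(methoxymethoxy)chroman-4-one, via aryne 19 (not isolated), via oxido acyl fluoride 20 (not isolated), via aryl caesium 21 (not isolated)
Conditions: CsF (3 equiv), 18-crown-6 (3 equiv), THF, 23 °C; 11 added over 4 h to 18 (1.3 equiv)
Reagents that add atoms: none
Why: Proposed new method: fluoride strips the silyl group from 11 to give aryne 19 and, in an equilibrium paid for by the ring strain of the β-lactone, opens the acyl–O bond of 18 to the oxido acyl fluoride 20; the alkoxide adds to the aryne, and the aryl anion 21 closes ring C by 6-exo-trig acyl substitution at C4 with return of fluoride, so that the C8a–C4a pair of ring A ends up inserted into the O1–C4 bond and the four-membered ring becomes the six-membered one. The closest known reactions are the insertion of arynes into the N–C(O) bond of β-lactams (four- to six-membered ring, 2,3-dihydroquinolin-4-ones), the aryne annulation of salicylates to xanthones (O-addition, then acyl trapping of the aryl anion in a six-membered closure) and the acyl-alkylation of 3,5-dialkoxyarynes with β-keto lactones; what is new is the O–C(O) bond of a lactone as the acceptor. No stereocentre is made: C2 comes in with 18 and none of its four bonds (O1, C3, aryl, H) is broken, so (S) is retained. The step needs regioselectivity on the aryne, and the C5 OMOM group beside C4a secures it, because its inductive pull distorts the aryne so that nucleophiles attack the remote carbon C8a and the charge develops at C4a; this also fixes geranyl at C6 and excludes the 8-geranyl isomer. It needs acyl–O rather than benzylic C2–O cleavage of the lactone, which the hard fluoride and alkoxide nucleophiles and the low temperature favour, and any oligoester formed from 20 and 18 still ends in an alkoxide that is arylated and unzipped to 22 in the same way. THF instead of MeCN keeps proton sources away from 21, so that acyl transfer should win over protonation.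

Step 13
Reactants: 22 (2S)-2-[3,4-bis(methoxymethoxy)phenyl]-6-geranyl-5,7-bis(methoxymethoxy)chroman-4-one
Product: 23 nymphaeol A
Conditions: 3 M aq HCl, MeOH, 50 °C
Reagents that add atoms: none
Why: Acid-catalysed acetal solvolysis (transacetalisation to dimethoxymethane) frees all four phenols; acid rather than base is used because C2 of a flavanone epimerises through base-induced opening to the chalcone, and the mild temperature should spare the geranyl alkenes.

Compound list
1 | phloroglucinol (benzene-1,3,5-triol) | Oc1cc(O)cc(O)c1 | starting material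
2 | 3,5-bis(methoxymethoxy)phenol | COCOc1cc(O)cc(OCOC)c1 | intermediate
3 | [3,5-bis(methoxymethoxy)phenoxy]triisopropylsilane | COCOc1cc(OCOC)cc(O[Si](C(C)C)(C(C)C)C(C)C)c1 | intermediate
4 | geranyl bromide, (2E)-1-bromo-3,7-dimethylocta-2,6-diene | CC(C)=CCC/C(C)=C/CBr | starting material
5 | 2,6-bis(methoxymethoxy)-4-(triisopropylsilyloxy)phenyllithium | [Li]c1c(OCOC)cc(O[Si](C(C)C)(C(C)C)C(C)C)cc1OCOC | intermediate
6 | [4-geranyl-3,5-bis(methoxymethoxy)phenoxy]triisopropylsilane | CC(C)=CCC/C(C)=C/Cc1c(OCOC)cc(O[Si](C(C)C)(C(C)C)C(C)C)cc1OCOC | intermediate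
7 | 4-geranyl-3,5-bis(methoxymethoxy)phenol | CC(C)=CCC/C(C)=C/Cc1c(OCOC)cc(O)cc1OCOC | intermediate
8 | 4-geranyl-2-iodo-3,5-bis(methoxymethoxy)phenol | CC(C)=CCC/C(C)=C/Cc1c(OCOC)cc(O)c(I)c1OCOC | intermediate
9 | [4-geranyl-2-iodo-3,5-bis(methoxymethoxy)phenoxy]trimethylsilane | CC(C)=CCC/C(C)=C/Cc1c(OCOC)cc(O[Si](C)(C)C)c(I)c1OCOC | intermediate
10 | lithium 4-geranyl-3,5-bis(methoxymethoxy)-2-(trimethylsilyl)phenoxide | CC(C)=CCC/C(C)=C/Cc1c(OCOC)cc([O-])c([Si](C)(C)C)c1OCOC.[Li+] | intermediate
11 | 4-geranyl-3,5-bis(methoxymethoxy)-2-(trimethylsilyl)phenyl trifluoromethanesulfonate | CC(C)=CCC/C(C)=C/Cc1c(OCOC)cc(OS(=O)(=O)C(F)(F)F)c([Si](C)(C)C)c1OCOC | intermediate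
12 | 3',4'-dihydroxyacetophenone | CC(=O)c1ccc(O)c(O)c1 | starting material
13 | 3',4'-bis(methoxymethoxy)acetophenone | CC(=O)c1ccc(OCOC)c(OCOC)c1 | intermediate
14 | ethyl 3-[3,4-bis(methoxymethoxy)phenyl]-3-oxopropanoate | CCOC(=O)CC(=O)c1ccc(OCOC)c(OCOC)c1 | intermediate
15 | ethyl (3S)-3-[3,4-bis(methoxymethoxy)phenyl]-3-hydroxypropanoate | CCOC(=O)C[C@@H](c1ccc(OCOC)c(OCOC)c1)O | intermediate
16 | (3S)-3-[3,4-bis(methoxymethoxy)phenyl]-3-hydroxypropanoic acid | OC(=O)C[C@@H](c1ccc(OCOC)c(OCOC)c1)O | intermediate
17 | benzenesulfonic (3S)-3-[3,4-bis(methoxymethoxy)phenyl]-3-hydroxypropanoic anhydride | O=C(OS(=O)(=O)c1ccccc1)C[C@@H](c1ccc(OCOC)c(OCOC)c1)O | intermediate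
18 | (4S)-4-[3,4-bis(methoxymethoxy)phenyl]oxetan-2-one | O=C1C[C@@H](c2ccc(OCOC)c(OCOC)c2)O1 | intermediate
19 | 4-geranyl-3,5-bis(methoxymethoxy)benzyne (triple bond between the later C4a and C8a) | CC(C)=CCC/C(C)=C/CC1=C(OCOC)C#CC=C1OCOC | intermediate
20 | caesium (1S)-1-[3,4-bis(methoxymethoxy)phenyl]-3-fluoro-3-oxopropan-1-olate | O=C(F)C[C@@H](c1ccc(OCOC)c(OCOC)c1)[O-].[Cs+] | intermediate
21 | aryl caesium: (3S)-3-[3,4-bis(methoxymethoxy)phenyl]-3-[2-caesio-4-geranyl-3,5-bis(methoxymethoxy)phenoxy]propanoyl fluoride | O=C(F)C[C@@H](c1ccc(OCOC)c(OCOC)c1)Oc1cc(OCOC)c(C/C=C(C)/CCC=C(C)C)c(OCOC)c1[Cs] | intermediate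
22 | (2S)-2-[3,4-bis(methoxymethoxy)phenyl]-6-geranyl-5,7-bis(methoxymethoxy)chroman-4-one | CC(C)=CCC/C(C)=C/Cc1c(OCOC)cc2c(c1OCOC)C(=O)C[C@@H](c1ccc(OCOC)c(OCOC)c1)O2 | intermediate
23 | nymphaeol A, (2S)-2-(3,4-dihydroxyphenyl)-6-geranyl-5,7-dihydroxychroman-4-one | CC(C)=CCC/C(C)=C/Cc1c(O)cc2c(c1O)C(=O)C[C@@H](c1ccc(O)c(O)c1)O2 | target

Total step count: 13. Longest linear sequence: 8 steps (steps 1 to 6, 12 and 13).

Steps most likely to fail

Step 12 (proposed new method).
- What may go wrong:
  - The lactone may open too slowly.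
  - The opened lactone may lose its β-oxygen by elimination to a cinnamoyl derivative.
  - The aryl anion may pick up a proton before acyl transfer.
  - The benzylic C2–O bond may cleave.
  - The basic medium may open the product ring, which would erode the configuration at C2.
- The fallback uses known chemistry, sets out from β-keto ester 14 and iodophenol 8, and comes back at 22.
- Transfer hydrogenation of 14 with the enantiomeric catalyst RuCl(p-cymene)[(R,R)-TsDPEN] would give the ethyl (3R)-hydroxy ester F1.
- MeNH(OMe)·HCl and iPrMgCl would turn F1 into the (3R)-hydroxy Weinreb amide F2, and TBSCl with imidazole would give its silyl ether F3.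
- Iodophenol 8 with n-BuLi (2.1 equiv, THF, −78 °C) would give the lithium 2-lithiophenoxide F4, which is acylated by F3 to the 2'-hydroxyaryl ketone F5.
- TBAF buffered with AcOH would free the (R)-benzylic alcohol of the hydroxy ketone F6.
- An intramolecular Mitsunobu etherification (PPh3, DIAD, THF, 0 °C) would close ring C with inversion to (S)-22.

Step 11.
- What may go wrong:
  - The electron-rich benzylic C–O bond may ionise during closure or on silica, with racemisation or decarboxylation.
  - The hydroxyl group may be sulfonylated in place of the carboxylate.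
- The fallback sets out from acid 16 and comes back at 18.
- PhSH and DCC with catalytic DMAP would give the S-phenyl thioester F7.
- F7 is closed under neutral buffered conditions by thiophilic activation with the divalent mercury salt Hg(O2CCF3)2 (Na2HPO4, MeCN, rt). No sulfonylating agent and no pyridinium salt then meets the benzylic alcohol, and the lactone is purified by crystallisation.

Step 13.
- What may go wrong:
  - Acid may cyclise the geranyl chain onto the neighbouring C5 or C7 phenol.
  - Methanol may add to the alkenes.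
  - The heterocycle may open slowly.
- The fallback sets out from 22 and comes back at 23.
- TMSOTf and 2,2'-bipyridyl (CH2Cl2, 0 °C) would exchange the four aryl MOM groups for silyl groups without a Brønsted acid, giving the tetrakis(trimethylsilyl) ether F8.
- Water at neutral pH would then hydrolyse F8 to 23.

Further compounds
F1 | step 12 | ethyl (3R)-3-[3,4-bis(methoxymethoxy)phenyl]-3-hydroxypropanoate | CCOC(=O)C[C@H](c1ccc(OCOC)c(OCOC)c1)O
F2 | step 12 | (3R)-3-[3,4-bis(methoxymethoxy)phenyl]-3-hydroxy-N-methoxy-N-methylpropanamide | CON(C)C(=O)C[C@H](c1ccc(OCOC)c(OCOC)c1)O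
F3 | step 12 | (3R)-3-[3,4-bis(methoxymethoxy)phenyl]-3-(tert-butyldimethylsilyloxy)-N-methoxy-N-methylpropanamide | CON(C)C(=O)C[C@H](c1ccc(OCOC)c(OCOC)c1)O[Si](C)(C)C(C)(C)C
F4 | step 12 | lithium 4-geranyl-2-lithio-3,5-bis(methoxymethoxy)phenoxide | CC(C)=CCC/C(C)=C/Cc1c(OCOC)cc([O-])c([Li])c1OCOC.[Li+]
F5 | step 12 | (3R)-3-[3,4-bis(methoxymethoxy)phenyl]-3-(tert-butyldimethylsilyloxy)-1-[3-geranyl-6-hydroxy-2,4-bis(methoxymethoxy)phenyl]propan-1-one | CC(C)=CCC/C(C)=C/Cc1c(OCOC)cc(O)c(c1OCOC)C(=O)C[C@H](c1ccc(OCOC)c(OCOC)c1)O[Si](C)(C)C(C)(C)C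
F6 | step 12 | (3R)-3-[3,4-bis(methoxymethoxy)phenyl]-3-hydroxy-1-[3-geranyl-6-hydroxy-2,4-bis(methoxymethoxy)phenyl]propan-1-one | CC(C)=CCC/C(C)=C/Cc1c(OCOC)cc(O)c(c1OCOC)C(=O)C[C@H](c1ccc(OCOC)c(OCOC)c1)O
F7 | step 11 | S-phenyl (3S)-3-[3,4-bis(methoxymethoxy)phenyl]-3-hydroxypropanethioate | O=C(Sc1ccccc1)C[C@@H](c1ccc(OCOC)c(OCOC)c1)O
F8 | step 13 | (2S)-2-[3,4-bis(trimethylsilyloxy)phenyl]-6-geranyl-5,7-bis(trimethylsilyloxy)chroman-4-one | CC(C)=CCC/C(C)=C/Cc1c(O[Si](C)(C)C)cc2c(c1O[Si](C)(C)C)C(=O)C[C@@H](c1ccc(O[Si](C)(C)C)c(O[Si](C)(C)C)c1)O2
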